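Per hour, what fraction of the D you have made is lost? Answer that and you can choose the set-up for the next run.

all flasks: Z 1.20 equiv

| run | G | time | remark |
|---|---|---|---|
| Thursday's | 0.50 M (fed, over 24.0 h) | 30 h | all but G at the start; G goes in evenly over 24.0 h, the run ends at 30 h |
| Wednesday's | 0.50 M | 30 h | everything together in a closed stirred flask, run for 30 h |
| Monday's | 0.50 M | 30 h | a tube with plug flow, the mixed feed as stated, residence time 30 h |
| Friday's | 0.50 M |  | a single well-mixed tank run continuously and read at steady state, 30 h in it on average |

1. the set-up with the highest share of D in all that became D or Q or D.L or G.D, at the outlet or at the end ("none" if the first two lie within 2 percentage points) (Thursday's / Wednesday's / Monday's / Friday's / none)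
2. share of D in all that became D or Q or D.L or G.D, at the outlet or at the end, Thursday's
3. share of D in all that became D or Q or D.L or G.D, at the outlet or at the end, Wednesday's
4. share of D in all that became D or Q or D.L or G.D, at the outlet or at the end, Monday's
5. share of D in all that became D or Q or D.L or G.D, at the outlet or at the end, Friday's

- a species is counted by the G in it: one G.D counts as two
- the stated concentrations are those of everything mixed, before any reaction; amounts are the same in each set-up
- the feed brings no volume worth counting
- run time (Thursday's): 30 h

    G + Z → D + L (k1 = 1.6 × 10⁻⁵ M⁻¹ s⁻¹)
    Z + D → Q + L (k2 = 2.8 × 10⁻⁵ M⁻¹ s⁻¹)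
    D + L → D.L (k3 = 7.0 × 10⁻⁶ M⁻¹ s⁻¹)
    G + D → G.D (k4 = 1.2 × 10⁻⁵ M⁻¹ s⁻¹)

1. Freeze G and Z at their charges. L is not charged, so I leave its step out. Call the fraction of D lost per hour, with G and Z held at their charges, the frozen loss rate, a pseudo-first-order constant. It comes to 0.0821 h⁻¹. At Wednesday's charges, Z takes D faster than G does, with a half-life of 11 h against 32 h.

2. Take D made evenly over a window, and let x be the loss rate times that window. The fraction kept is one minus e to the minus x, all over x. Wednesday's flask has a window of 30 h, so x is 2.46 and the share is 37.1%. Monday's tube has the same time history, so it gives 37.1%.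

3. Friday's tank holds a steady mixture, so its share is one over one plus x: 28.9%.

4. For Thursday's flask, I reckon G as climbing evenly for 24.0 h and then standing. I take the making of D to follow G, so the reckoned mean age of D at the end is 10.3 h, younger than the 15.0 h reckoned for Wednesday's flask. Take twice that age as the window. Then x is 1.70 and the share is 48.1%.

5. So charge Z and feed G. My choice is Thursday's, ahead by 11 percentage points, more than the margin of 2 points.

The forecast chose Thursday's, with 47% there against 34%, 34% and 33.3% for Wednesday's, Monday's and Friday's, since “most D forms late and has little time to be consumed”.

The simulation gives Thursday's: 47.7% for Thursday's, then 35.2%, 35.2% and 33.3% for Wednesday's, Monday's and Friday's.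

With the dose squeezed into a tenth of the run, Thursday's flask gave 36.6%. Now cut Z in Thursday's flask to 0.720 equiv. The frozen loss rate becomes 0.0579 h⁻¹, so x is 1.20 and the reckoned share is 58.3%. That flask gave 55.4%.

Its constants were drawn at random within sensible limits.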